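**Retrosynthetic overview**

- The strategy rests on ring B, a hexasubstituted benzene in which three oxygens in different states (C2'–OH, C4'–OH, C6'–OMe) alternate with three carbon substituents (C1' methylene bridge, C3' prenyl, C5' isobutyryl).
- Last disconnection: the C1'–CH2–C3 bond to the pyranone (ring A), made by Michael capture of a ring B ortho-quinone methide by 6-ethyl-4-hydroxy-5-methylpyran-2-one, itself built from pentan-3-one and malonyl dichloride.
- C5'–acyl bond: bromination of the one aryl C–H, Br/Li exchange, addition to isobutyraldehyde, oxidation.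
- Ring B: benzannulation of a 4-prenyl-3-silyloxycyclobutenone with a methoxyalkyne that carries the bridge carbon (forms C1'–C2', C5'–C6', C2'–C3').
- Ring order: cyclobutenone by (2+2) of prenylketene with (triisopropylsilyloxy)ethyne, then ring B; ring A is made separately; the final coupling closes no ring.

Key step: step 5

Remark: the target has no stereocentre; the racemic centres that arise on the way (cyclobutenone C4, the annulation intermediates, the carbinol) are all removed later, so no stereocontrol is needed.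

**Route**

Step 1
Reactants: 1 5-methylhex-4-enoic acid
Product: 2 5-methylhex-4-enoyl chloride
Conditions: (COCl)2, DMF (cat.), CH2Cl2, 0 °C to rt; used crude
Reagents that add atoms: oxalyl chloride, O=C(Cl)C(Cl)=O
Why: Acid chloride formation through the catalytic chloroiminium species is mild enough at 0 °C to leave the trisubstituted alkene untouched.

Step 2
Reactants: 3 acetylene
Product: 6 (triisopropylsilyloxy)ethyne, via lithium acetylide 4 (not isolated), via lithium ethynolate 5 (not isolated)
Conditions: n-BuLi, THF (saturated with 3), −78 °C; t-BuOOLi (from t-BuOOH, LiN(SiMe3)2), −78 to −10 °C; i-Pr3SiOTf, −78 to 0 °C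
Reagents that add atoms: tert-butyl hydroperoxide, CC(C)(C)OO; triisopropylsilyl trifluoromethanesulfonate, CC(C)[Si](C(C)C)(C(C)C)OS(=O)(=O)C(F)(F)F
Why: Oxygenation of a lithium acetylide by the electrophilic peroxide oxygen gives the ynolate, which the bulky silyl triflate should capture on oxygen (acetylide oxidation then ynolate O-silylation, the usual entry to triisopropylsilyl ynol ethers from terminal alkynes).

Step 3
Reactants: 2 5-methylhex-4-enoyl chloride; 6 (triisopropylsilyloxy)ethyne
Product: 8 4-(3-methylbut-2-enyl)-3-(triisopropylsilyloxy)cyclobut-2-en-1-one (racemic), via prenylketene 7 (not isolated)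
Conditions: Et3N, CH2Cl2, rt; 2 added slowly to 6 (1.5 equiv)
Reagents that add atoms: none
Why: Dehydrochlorination gives the aldoketene, whose carbonyl carbon bonds to the unsubstituted nucleophilic carbon of the silyl ynol ether in a ketene–ynol ether (2+2) cycloaddition, placing OSi at C3 and prenyl at C4; C4 forms racemic and is destroyed in step 5.

Step 4
Reactants: 9 2-chloro-1,1-dimethoxyethane
Product: 12 tert-butyl(3-methoxyprop-2-ynoxy)dimethylsilane, via lithium methoxyacetylide 10 (not isolated), via lithium alkoxide 11 (not isolated)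
Conditions: LiNEt2 (3 equiv), THF, 0 °C; (CH2O)n, −78 °C to rt; TBSCl (excess), DMAP (cat.), 0 °C to rt
Reagents that add atoms: paraformaldehyde (formaldehyde), C=O; tert-butyldimethylsilyl chloride, CC(C)(C)[Si](C)(C)Cl
Why: Double elimination and deprotonation of the chloroacetal gives the alkoxyacetylide, which adds to formaldehyde (acetylide 1,2-addition); silylating the alkoxide in the same flask avoids isolating the acid-labile 3-alkoxypropargyl alcohol.

Step 5
Reactants: 8 4-(3-methylbut-2-enyl)-3-(triisopropylsilyloxy)cyclobut-2-en-1-one; 12 tert-butyl(3-methoxyprop-2-ynoxy)dimethylsilane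
Product: 17 2-[(tert-butyldimethylsilyloxy)methyl]-3-methoxy-6-(3-methylbut-2-enyl)-5-(triisopropylsilyloxy)phenol, via silyloxy vinylketene 13 (not isolated), via vinylcyclobutenone 14 (not isolated), via dienylketene 15 (not isolated), via cyclohexadienone 16 (not isolated)
Conditions: 12 (1.5 equiv), toluene, 80 °C, then 110 °C, argon
Reagents that add atoms: none
Why: Thermal 4π electrocyclic opening of 8 gives vinylketene 13, whose ketene carbonyl carbon bonds to the nucleophilic carbon of ynol ether 12 (the one bearing CH2OTBS) in a regioselective (2+2) cycloaddition to vinylcyclobutenone 14, forming C1'–C2' and C5'–C6'. A second 4π opening gives dienylketene 15, ring B closes by 6π electrocyclization (C2'–C3') to cyclohexadienone 16, and tautomerization gives phenol 17. The closest known reaction is the Danheiser benzannulation of cyclobutenones with alkoxy- and silyloxyalkynes to resorcinol derivatives; the 3-silyloxy group on the cyclobutenone extends it to the phloroglucinol pattern. No stereocentre survives, since the racemic centres of 8, 14 and 16 are erased on aromatization. The step needs regiocontrol in the (2+2) event, which the polarization of the ketene (electrophilic carbonyl carbon) and of the ynol ether secures, placing OMe meta and the CH2OTBS carbon ortho to the new hydroxyl; the isolated prenyl alkene should not compete as a ketenophile.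

Step 6
Reactants: 17 2-[(tert-butyldimethylsilyloxy)methyl]-3-methoxy-6-(3-methylbut-2-enyl)-5-(triisopropylsilyloxy)phenol
Product: 18 4-bromo-2-[(tert-butyldimethylsilyloxy)methyl]-3-methoxy-6-(3-methylbut-2-enyl)-5-(triisopropylsilyloxy)phenol
Conditions: NBS (1.0 equiv), CH2Cl2, −78 °C, dark
Reagents that add atoms: N-bromosuccinimide, O=C1CCC(=O)N1Br
Why: Electrophilic aromatic bromination at the only aryl C–H (C5'), which is para to the free phenol and ortho to two oxygens, should outrun any reaction at the prenyl alkene at −78 °C.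

Step 7
Reactants: 18 4-bromo-2-[(tert-butyldimethylsilyloxy)methyl]-3-methoxy-6-(3-methylbut-2-enyl)-5-(triisopropylsilyloxy)phenol
Product: 19 1-bromo-4-(tert-butyldimethylsilyloxy)-5-[(tert-butyldimethylsilyloxy)methyl]-6-methoxy-3-(3-methylbut-2-enyl)-2-(triisopropylsilyloxy)benzene
Conditions: TBSCl, imidazole, DMF, rt
Reagents that add atoms: tert-butyldimethylsilyl chloride, CC(C)(C)[Si](C)(C)Cl
Why: Imidazole-mediated silylation masks the acidic phenol before organolithium chemistry and leaves all three oxygen protecting groups removable by fluoride.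

Step 8
Reactants: 19 1-bromo-4-(tert-butyldimethylsilyloxy)-5-[(tert-butyldimethylsilyloxy)methyl]-6-methoxy-3-(3-methylbut-2-enyl)-2-(triisopropylsilyloxy)benzene; 20 2-methylpropanal
Product: 22 1-[4-(tert-butyldimethylsilyloxy)-5-[(tert-butyldimethylsilyloxy)methyl]-6-methoxy-3-(3-methylbut-2-enyl)-2-(triisopropylsilyloxy)phenyl]-2-methylpropan-1-ol (racemic), via aryllithium 21 (not isolated)
Conditions: n-BuLi, THF, −78 °C; then 20, −78 °C
Reagents that add atoms: none
Why: Bromine–lithium exchange at −78 °C is faster than benzylic deprotonation and than O-to-C migration of the bulky triisopropylsilyl group, and the aryllithium adds to the aldehyde (1,2-addition); the carbinol centre is racemic and is removed in step 9.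

Step 9
Reactants: 22 the carbinol from step 8
Product: 23 1-[4-(tert-butyldimethylsilyloxy)-5-[(tert-butyldimethylsilyloxy)methyl]-6-methoxy-3-(3-methylbut-2-enyl)-2-(triisopropylsilyloxy)phenyl]-2-methylpropan-1-one
Conditions: Dess–Martin periodinane, CH2Cl2, 0 °C to rt
Reagents that add atoms: none
Why: Dess–Martin oxidation converts the benzylic alcohol to the aryl ketone under near-neutral conditions that should spare the silyl ethers and the prenyl alkene.

Step 10
Reactants: 24 pentan-3-one
Product: 25 3-(trimethylsilyloxy)pent-2-ene (E/Z mixture)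
Conditions: Me3SiOTf, Et3N, CH2Cl2, 0 °C
Reagents that add atoms: trimethylsilyl trifluoromethanesulfonate, C[Si](C)(C)OS(=O)(=O)C(F)(F)F
Why: Soft enolization and O-silylation of a symmetric ketone gives a single regioisomeric silyl enol ether, whose alkene geometry is irrelevant.

Step 11
Reactants: 25 3-(trimethylsilyloxy)pent-2-ene; 26 malonyl dichloride
Product: 28 6-ethyl-4-hydroxy-5-methylpyran-2-one, via diketo acid chloride 27 (not isolated)
Conditions: Et2O, −78 °C to rt
Reagents that add atoms: none
Why: C-acylation of the silyl enol ether by malonyl dichloride followed by cyclizing O-acylation of the diketone enol is an established route to 5,6-dialkyl-4-hydroxypyran-2-ones (ring A).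

Step 12
Reactants: 23 the aryl ketone from step 9; 28 6-ethyl-4-hydroxy-5-methylpyran-2-one
Product: 31 6-ethyl-4-hydroxy-3-[[2,4-dihydroxy-6-methoxy-3-(3-methylbut-2-enyl)-5-(2-methylpropanoyl)phenyl]methyl]-5-methylpyran-2-one, via ortho-hydroxybenzyl alcohol 29 (not isolated), via ortho-quinone methide 30 (not isolated)
Conditions: Bu4NF, AcOH, 28 (3 equiv), THF, 0 °C to rt; then 50 °C
Reagents that add atoms: none
Why: Fluoride desilylation frees both phenols and the benzylic alcohol, the resulting ortho-hydroxybenzyl alcohol of an acylphloroglucinol should lose water on mild warming to the ortho-quinone methide, and C3 of the 4-hydroxypyranone adds to it (Michael addition with rearomatization), the way methylene-bridged acylphloroglucinols are known to form.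

**Compound list**

1 | 5-methylhex-4-enoic acid | CC(C)=CCCC(=O)O | starting material
2 | 5-methylhex-4-enoyl chloride | CC(C)=CCCC(=O)Cl | intermediate
3 | acetylene | C#C | starting material
4 | lithium acetylide | [Li]C#C | intermediate (not isolated)
5 | lithium ethynolate | [Li+].[O-]C#C | intermediate (not isolated)
6 | (triisopropylsilyloxy)ethyne | C#CO[Si](C(C)C)(C(C)C)C(C)C | intermediate
7 | 5-methylhexa-1,4-dien-1-one (prenylketene) | CC(C)=CCC=C=O | intermediate (not isolated)
8 | 4-(3-methylbut-2-enyl)-3-(triisopropylsilyloxy)cyclobut-2-en-1-one (racemic) | CC(C)=CCC1C(=O)C=C1O[Si](C(C)C)(C(C)C)C(C)C | intermediate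
9 | 2-chloro-1,1-dimethoxyethane | COC(CCl)OC | starting material
10 | lithium methoxyacetylide | [Li]C#COC | intermediate (not isolated)
11 | lithium 3-methoxyprop-2-yn-1-olate | [Li+].[O-]CC#COC | intermediate (not isolated)
12 | tert-butyl(3-methoxyprop-2-ynoxy)dimethylsilane | COC#CCO[Si](C)(C)C(C)(C)C | intermediate
13 | (3Z)-7-methyl-3-(triisopropylsilyloxy)octa-1,3,6-trien-1-one | O=C=C/C(O[Si](C(C)C)(C(C)C)C(C)C)=C/CC=C(C)C | intermediate (not isolated)
14 | 2-[(tert-butyldimethylsilyloxy)methyl]-3-methoxy-4-[(1Z)-5-methyl-1-(triisopropylsilyloxy)hexa-1,4-dienyl]cyclobut-2-en-1-one (racemic) | COC1=C(CO[Si](C)(C)C(C)(C)C)C(=O)C1/C(O[Si](C(C)C)(C(C)C)C(C)C)=C/CC=C(C)C | intermediate (not isolated)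
15 | (3E,5Z)-2-[(tert-butyldimethylsilyloxy)methyl]-3-methoxy-9-methyl-5-(triisopropylsilyloxy)deca-1,3,5,8-tetraen-1-one | O=C=C(CO[Si](C)(C)C(C)(C)C)/C(OC)=C\C(O[Si](C(C)C)(C(C)C)C(C)C)=C\CC=C(C)C | intermediate (not isolated)
16 | 2-[(tert-butyldimethylsilyloxy)methyl]-3-methoxy-6-(3-methylbut-2-enyl)-5-(triisopropylsilyloxy)cyclohexa-2,4-dien-1-one (racemic) | COC1=C(CO[Si](C)(C)C(C)(C)C)C(=O)C(CC=C(C)C)C(O[Si](C(C)C)(C(C)C)C(C)C)=C1 | intermediate (not isolated)
17 | 2-[(tert-butyldimethylsilyloxy)methyl]-3-methoxy-6-(3-methylbut-2-enyl)-5-(triisopropylsilyloxy)phenol | COc1cc(O[Si](C(C)C)(C(C)C)C(C)C)c(CC=C(C)C)c(O)c1CO[Si](C)(C)C(C)(C)C | intermediate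
18 | 4-bromo-2-[(tert-butyldimethylsilyloxy)methyl]-3-methoxy-6-(3-methylbut-2-enyl)-5-(triisopropylsilyloxy)phenol | COc1c(Br)c(O[Si](C(C)C)(C(C)C)C(C)C)c(CC=C(C)C)c(O)c1CO[Si](C)(C)C(C)(C)C | intermediate
19 | 1-bromo-4-(tert-butyldimethylsilyloxy)-5-[(tert-butyldimethylsilyloxy)methyl]-6-methoxy-3-(3-methylbut-2-enyl)-2-(triisopropylsilyloxy)benzene | COc1c(Br)c(O[Si](C(C)C)(C(C)C)C(C)C)c(CC=C(C)C)c(O[Si](C)(C)C(C)(C)C)c1CO[Si](C)(C)C(C)(C)C | intermediate
20 | 2-methylpropanal | CC(C)C=O | starting material
21 | [4-(tert-butyldimethylsilyloxy)-5-[(tert-butyldimethylsilyloxy)methyl]-6-methoxy-3-(3-methylbut-2-enyl)-2-(triisopropylsilyloxy)phenyl]lithium | COc1c([Li])c(O[Si](C(C)C)(C(C)C)C(C)C)c(CC=C(C)C)c(O[Si](C)(C)C(C)(C)C)c1CO[Si](C)(C)C(C)(C)C | intermediate (not isolated)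
22 | 1-[4-(tert-butyldimethylsilyloxy)-5-[(tert-butyldimethylsilyloxy)methyl]-6-methoxy-3-(3-methylbut-2-enyl)-2-(triisopropylsilyloxy)phenyl]-2-methylpropan-1-ol (racemic) | COc1c(C(O)C(C)C)c(O[Si](C(C)C)(C(C)C)C(C)C)c(CC=C(C)C)c(O[Si](C)(C)C(C)(C)C)c1CO[Si](C)(C)C(C)(C)C | intermediate
23 | 1-[4-(tert-butyldimethylsilyloxy)-5-[(tert-butyldimethylsilyloxy)methyl]-6-methoxy-3-(3-methylbut-2-enyl)-2-(triisopropylsilyloxy)phenyl]-2-methylpropan-1-one | COc1c(C(=O)C(C)C)c(O[Si](C(C)C)(C(C)C)C(C)C)c(CC=C(C)C)c(O[Si](C)(C)C(C)(C)C)c1CO[Si](C)(C)C(C)(C)C | intermediate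
24 | pentan-3-one | CCC(=O)CC | starting material
25 | 3-(trimethylsilyloxy)pent-2-ene (E/Z mixture) | CC=C(CC)O[Si](C)(C)C | intermediate
26 | malonyl dichloride | O=C(Cl)CC(=O)Cl | starting material
27 | 4-methyl-3,5-dioxoheptanoyl chloride (racemic) | CCC(=O)C(C)C(=O)CC(=O)Cl | intermediate (not isolated)
28 | 6-ethyl-4-hydroxy-5-methylpyran-2-one | CCc1oc(=O)cc(O)c1C | intermediate
29 | 1-[2,4-dihydroxy-5-(hydroxymethyl)-6-methoxy-3-(3-methylbut-2-enyl)phenyl]-2-methylpropan-1-one | COc1c(C(=O)C(C)C)c(O)c(CC=C(C)C)c(O)c1CO | intermediate (not isolated)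
30 | 3-hydroxy-5-methoxy-6-methylidene-2-(3-methylbut-2-enyl)-4-(2-methylpropanoyl)cyclohexa-2,4-dien-1-one | C=C1C(=O)C(CC=C(C)C)=C(O)C(C(=O)C(C)C)=C1OC | intermediate (not isolated)
31 | 6-ethyl-4-hydroxy-3-[[2,4-dihydroxy-6-methoxy-3-(3-methylbut-2-enyl)-5-(2-methylpropanoyl)phenyl]methyl]-5-methylpyran-2-one | CCc1oc(=O)c(Cc2c(O)c(CC=C(C)C)c(O)c(C(=O)C(C)C)c2OC)c(O)c1C | target

**Step count**

Total steps: 12. Longest linear sequence: 8 steps (1 or 2, then 3, 5, 6, 7, 8, 9, 12).

**Steps most likely to fail**

Step 5 (benzannulation). The vinylogous silyl ester may lose its silyl group, or the vinylketene may dimerize, before the (2+2) event; the vinylcyclobutenone may also stall before the 6π closure. The fallback gives up the annulation and builds ring B by classical phloroglucinol chemistry; it sets out from pyranone 28 and comes back at target 31. 5-Methoxybenzene-1,3-diol F1 would be acylated with isobutyryl chloride and AlCl3 (Friedel–Crafts, regioisomers separated) to 1-(2,4-dihydroxy-6-methoxyphenyl)-2-methylpropan-1-one F2. C-Prenylation with 1-bromo-3-methylbut-2-ene and aqueous KOH at the carbon between the two hydroxyls would give 1-[2,4-dihydroxy-6-methoxy-3-(3-methylbut-2-enyl)phenyl]-2-methylpropan-1-one F3. Pyranone 28 would be converted with dimethyl(methylidene)ammonium iodide into the Mannich base 3-[(dimethylamino)methyl]-6-ethyl-4-hydroxy-5-methylpyran-2-one F4. On warming with F3 this loses dimethylamine to 6-ethyl-5-methyl-3-methylidenepyran-2,4-dione F5, which the one free ring carbon of F3 captures to give 31.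

Step 2 (silyl ynol ether). Mono-lithium acetylide may disproportionate during the oxygenation, and the ynolate may be silylated on carbon (giving the silylketene) in place of oxygen. The fallback avoids the silyl ynol ether; it sets out from acid chloride 2 and comes back at cyclobutenone 8. Ketene generation from 2 with Et3N in the presence of tert-butoxyethyne F6 (a known ynol ether made by dehydrobromination of the bromovinyl ether) would give 3-tert-butoxy-4-(3-methylbut-2-enyl)cyclobut-2-en-1-one F7. Treatment with i-Pr3SiOTf and 2,6-lutidine would silylate the carbonyl oxygen and expel the tert-butyl group as 2-methylpropene, as in the conversion of tert-butyl esters to silyl esters. No carbon is protonated, so the ring double bond stays in place and the product is 8.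

Step 6 (bromination). Bromonium formation at the prenyl alkene with capture by the neighbouring phenol (bromoetherification), or ipso attack on the ring, may compete with substitution at C5'. The fallback introduces the C5' carbon without a halogen; it sets out from phenol 17 and comes back at carbinol 22. Silylation of 17 (TBSCl, imidazole, DMF) would give tert-butyl-[2-[(tert-butyldimethylsilyloxy)methyl]-3-methoxy-6-(3-methylbut-2-enyl)-5-(triisopropylsilyloxy)phenoxy]dimethylsilane F8. Vilsmeier–Haack formylation (POCl3, DMF, 0 °C) at the only free ring position would give 4-(tert-butyldimethylsilyloxy)-5-[(tert-butyldimethylsilyloxy)methyl]-6-methoxy-3-(3-methylbut-2-enyl)-2-(triisopropylsilyloxy)benzaldehyde F9. Addition of i-PrMgCl (THF, −78 °C) would then give 22.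

**Further compounds**

F1 | step 5 | 5-methoxybenzene-1,3-diol | COc1cc(O)cc(O)c1
F2 | step 5 | 1-(2,4-dihydroxy-6-methoxyphenyl)-2-methylpropan-1-one | COc1cc(O)cc(O)c1C(=O)C(C)C
F3 | step 5 | 1-[2,4-dihydroxy-6-methoxy-3-(3-methylbut-2-enyl)phenyl]-2-methylpropan-1-one | COc1cc(O)c(CC=C(C)C)c(O)c1C(=O)C(C)C
F4 | step 5 | 3-[(dimethylamino)methyl]-6-ethyl-4-hydroxy-5-methylpyran-2-one | CCc1oc(=O)c(CN(C)C)c(O)c1C
F5 | step 5 | 6-ethyl-5-methyl-3-methylidenepyran-2,4-dione | CCC1=C(C)C(=O)C(=C)C(=O)O1
F6 | step 2 | tert-butoxyethyne | C#COC(C)(C)C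
F7 | step 2 | 3-tert-butoxy-4-(3-methylbut-2-enyl)cyclobut-2-en-1-one (racemic) | CC(C)=CCC1C(=O)C=C1OC(C)(C)C
F8 | step 6 | tert-butyl-[2-[(tert-butyldimethylsilyloxy)methyl]-3-methoxy-6-(3-methylbut-2-enyl)-5-(triisopropylsilyloxy)phenoxy]dimethylsilane | COc1cc(O[Si](C(C)C)(C(C)C)C(C)C)c(CC=C(C)C)c(O[Si](C)(C)C(C)(C)C)c1CO[Si](C)(C)C(C)(C)C
F9 | step 6 | 4-(tert-butyldimethylsilyloxy)-5-[(tert-butyldimethylsilyloxy)methyl]-6-methoxy-3-(3-methylbut-2-enyl)-2-(triisopropylsilyloxy)benzaldehyde | COc1c(C=O)c(O[Si](C(C)C)(C(C)C)C(C)C)c(CC=C(C)C)c(O[Si](C)(C)C(C)(C)C)c1CO[Si](C)(C)C(C)(C)C
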